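Cuts, in jatrophane numbering (ring C1–C4 and C15, enal C5–C7, chain C8–C14): C5=C6 by cross-metathesis, C13–C14 by crotylsilane plus aldehyde, and the ring bond C3–C4, which is traced back to a C3–C5 bond.
The ring cut turns cyclopentane C15–C1–C2–C3–C4 with exocyclic C5 into cyclohexane C15–C1–C2–C3–C5–C4. This is the ring of (−)-shikimic acid: its C1 = C15, C2 = C4, C3 = C5, C4 = C3, C5 = C2, C6 = C1 and CO2H = C14.
Enabling feature: C4 carries the formyl-level carbon C5 and lies between the carbinol carbons C3 and C15, with C5, O3 and O15 all on one face. A pinacol-type shift of C3 from a carbinol C5 to a sulfonate-bearing C4 leaves exactly this pattern.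
Forward: shikimate → 4,5-epoxide → CH3 at C2 → benzoate at O3 → syn diol at C15/C4 → equatorial tosylate → six-to-five ring contraction → C4 vinyl and C14 aldehyde → union with silane fragment C8–C13 → acetates → enal.
Stereochemistry: C3 is kept from shikimic acid and C2 comes by double inversion at its C5. C15 and the C4 leaving group are set by hydroxyl-directed dihydroxylation, and C4 by inversion in the shift. C14 is set by chelation, and C13 with the E-C11=C12 bond by a silane made from (S)-but-3-yn-2-ol.

Key step: step 11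

Remark on the chemistry: commercial (−)-shikimic acid (3R,4S,5R) and (S)-but-3-yn-2-ol are taken as enantiopure. Target atoms keep their jatrophane numbers in all intermediates.

Step 1
Reactants: 1 (S)-but-3-yn-2-ol; 2 dimethyl(phenyl)silane
Product: 3 (2S,3E)-4-[dimethyl(phenyl)silyl]but-3-en-2-ol
Conditions: Pt2[(CH2=CHSiMe2)2O]3 (0.5 mol %), P(t-Bu)3, THF, rt
Reagents that add atoms: none
Why: Platinum-catalysed syn hydrosilylation of a terminal alkyne places silicon on the terminal carbon and gives the E-vinylsilane without touching the carbinol stereocenter.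

Step 2
Reactants: 3 (2S,3E)-4-[dimethyl(phenyl)silyl]but-3-en-2-ol; 4 2-methylpropanoyl chloride
Product: 5 (2S,3E)-4-[dimethyl(phenyl)silyl]but-3-en-2-yl 2-methylpropanoate
Conditions: Et3N, DMAP (cat.), CH2Cl2, 0 °C to rt
Reagents that add atoms: none
Why: DMAP-catalysed O-acylation of a secondary alcohol proceeds with retention because the C–O bond is not broken.

Step 3
Reactants: 5 (2S,3E)-4-[dimethyl(phenyl)silyl]but-3-en-2-yl 2-methylpropanoate
Product: 8 (3R,4E)-3-[dimethyl(phenyl)silyl]-2,2-dimethylhex-4-enoic acid, via silyl ketene acetal 6 (not isolated), via trimethylsilyl ester 7 (not isolated)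
Conditions: LiN(i-Pr)2, THF, −78 °C; TMSCl; −78 °C to 60 °C; then 1 M HCl
Reagents that add atoms: none
Why: Ireland–Claisen rearrangement through a chair with the carbinol methyl equatorial transfers chirality suprafacially, which sets the silyl-bearing carbon (future C11, R), the quaternary C10 and the E-propenyl unit; the symmetric isobutyrate ketene acetal raises no geometry issue.

Step 4
Reactants: 8 (3R,4E)-3-[dimethyl(phenyl)silyl]-2,2-dimethylhex-4-enoic acid
Product: 9 (4R,5E)-4-[dimethyl(phenyl)silyl]-3,3-dimethylhept-5-en-2-one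
Conditions: MeLi (2.2 equiv), Et2O, 0 °C to rt; then H2O
Reagents that add atoms: methyllithium [Li]C
Why: Addition of methyllithium to a lithium carboxylate stops at the dilithio gem-diolate and gives the methyl ketone on hydrolysis, and the alpha carbon is quaternary so nothing can epimerise.

Step 5
Reactants: 10 (−)-shikimic acid
Product: 11 methyl shikimate, methyl (3R,4S,5R)-3,4,5-trihydroxycyclohex-1-ene-1-carboxylate
Conditions: MeOH, camphorsulfonic acid (cat.), reflux
Reagents that add atoms: methanol CO
Why: Fischer esterification leaves the three carbinol centres untouched.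

Step 6
Reactants: 11 methyl shikimate
Product: 12 methyl (1S,5R,6R)-5-hydroxy-7-oxabicyclo[4.1.0]hept-3-ene-3-carboxylate (epoxide on future C3/C2, cis to the allylic OH on future C5)
Conditions: PPh3, DIAD, THF, 0 °C to rt
Reagents that add atoms: none
Why: In this intramolecular Mitsunobu etherification the least hindered equatorial 5-OH is activated and displaced by the trans 4-OH, with the first inversion at future C2 and retention at future C3.

Step 7
Reactants: 12 methyl (1S,5R,6R)-5-hydroxy-7-oxabicyclo[4.1.0]hept-3-ene-3-carboxylate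
Product: 13 methyl (3R,4S,5R)-3,4-dihydroxy-5-methylcyclohex-1-ene-1-carboxylate
Conditions: AlMe3 (3 equiv), CH2Cl2/hexane, −78 °C to 0 °C; aq. KNaC4H4O6
Reagents that add atoms: trimethylaluminium C[Al](C)C
Why: Trialkylaluminium opening of a 2,3-epoxy alcohol goes through the aluminium alkoxide at the distal epoxide carbon with inversion, so the methyl enters C2 anti to O3 (second inversion at this carbon), and the enoate is inert to AlMe3 at this temperature.

Step 8
Reactants: 13 methyl (3R,4S,5R)-3,4-dihydroxy-5-methylcyclohex-1-ene-1-carboxylate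
Product: 14 methyl (3R,4S,5R)-4-(benzoyloxy)-3-hydroxy-5-methylcyclohex-1-ene-1-carboxylate
Conditions: BzCl (1.1 equiv), 2-aminoethyl diphenylborinate (10 mol %), i-Pr2NEt, MeCN, rt
Reagents that add atoms: benzoyl chloride O=C(Cl)c1ccccc1
Why: Borinic-acid-catalysed monoacylation of a cis-1,2-diol acylates the equatorial oxygen of the borinate, here O3, and leaves the pseudoaxial allylic O5–H free.

Step 9
Reactants: 14 methyl (3R,4S,5R)-4-(benzoyloxy)-3-hydroxy-5-methylcyclohex-1-ene-1-carboxylate
Product: 16 methyl (1R,2S,3R,4S,5R)-4-(benzoyloxy)-1,2,3-trihydroxy-5-methylcyclohexane-1-carboxylate, via osmate ester 15 (not isolated)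
Conditions: OsO4 (1.05 equiv), TMEDA, CH2Cl2, −78 °C to rt; then aq. Na2SO3, THF
Reagents that add atoms: osmium tetroxide O=[Os](=O)(=O)=O
Why: In this hydrogen-bond-directed syn dihydroxylation the allylic O5–H binds the OsO4·TMEDA complex and delivers it to its own face, which sets C15 (R) and places the C4 oxygen cis to O5, O3 and O15.

Step 10
Reactants: 16 methyl (1R,2S,3R,4S,5R)-4-(benzoyloxy)-1,2,3-trihydroxy-5-methylcyclohexane-1-carboxylate
Product: 17 methyl (1R,2S,3S,4S,5R)-4-(benzoyloxy)-1,3-dihydroxy-5-methyl-2-(tosyloxy)cyclohexane-1-carboxylate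
Conditions: TsCl (1.2 equiv), Bu2SnO (10 mol %), Et3N, CH2Cl2, rt
Reagents that add atoms: 4-methylbenzenesulfonyl chloride Cc1ccc(cc1)S(=O)(=O)Cl
Why: Stannylene-catalysed monosulfonylation of a cis-diol reacts at the equatorial oxygen, and O4 is the only equatorial hydroxyl (O5 is axial, O15 is axial and tertiary) and the equatorial partner of both possible stannylene acetals.

Step 11
Reactants: 17 methyl (1R,2S,3S,4S,5R)-4-(benzoyloxy)-1,3-dihydroxy-5-methyl-2-(tosyloxy)cyclohexane-1-carboxylate
Product: 18 methyl (1R,2S,3S,4R)-3-(benzoyloxy)-2-formyl-1-hydroxy-4-methylcyclopentane-1-carboxylate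
Conditions: Et2AlCl (2.5 equiv), CH2Cl2, −78 °C to −20 °C; pH 7 buffer
Reagents that add atoms: none
Why: Et2AlCl turns the two free hydroxyls into aluminium alkoxides and binds the sulfonate; in the ground-state chair (CO2Me, OTs, OBz and CH3 equatorial, O15 and O5 axial) the C4–OTs bond is antiperiplanar to the ring bond C5–C3, so the O5 lone pair pushes, C3 moves from C5 to C4 as tosylate leaves, and C5 is expelled from the ring as the formyl group. The closest known reaction type is the organoaluminium-promoted pinacol-type (semipinacol) rearrangement of 2-sulfonyloxy alcohols and the ring contraction of cyclohexane-1,2-diol monosulfonates with an equatorial leaving group. The five-membered ring C15–C1–C2–C3–C4 is closed by a suprafacial 1,2-alkyl shift, that is by backside attack of the C5–C3 sigma bond on C4, not by cyclisation of an open chain. C4 is the only new stereocenter and is fixed by inversion at the sulfonate carbon set in step 9, while the migrating C3 keeps its configuration and C2 and C15 are spectators, which puts C5, O3 and O15 on one face. The step needs migration of C3 rather than of C1 (the bond C15–C1 is also antiperiplanar), and a push from O15 is disfavoured because it would build a carbonyl carbon next to the ester, an alpha-keto ester. Hydride shift, epoxide closure and elimination are shut out because neither neighbouring carbon holds a hydrogen or an oxygen antiperiplanar to the equatorial leaving group.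

Step 12
Reactants: 18 methyl (1R,2S,3S,4R)-3-(benzoyloxy)-2-formyl-1-hydroxy-4-methylcyclopentane-1-carboxylate
Product: 19 methyl (1R,2S,3S,4R)-3-(benzoyloxy)-2-ethenyl-1-hydroxy-4-methylcyclopentane-1-carboxylate
Conditions: Zn, CH2Br2, TiCl4, THF/CH2Cl2, 0 °C to rt
Reagents that add atoms: dibromomethane BrCBr
Why: Takai–Lombardo methylenation uses a non-basic gem-dimetallic reagent that reacts with the aldehyde faster than with the esters, so it should cause neither enolisation at C4, nor retro-aldol cleavage, nor loss of benzoate.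

Step 13
Reactants: 19 methyl (1R,2S,3S,4R)-3-(benzoyloxy)-2-ethenyl-1-hydroxy-4-methylcyclopentane-1-carboxylate
Product: 20 (1S,2S,3R,5R)-2-ethenyl-3-hydroxy-3-(hydroxymethyl)-5-methylcyclopentyl benzoate (C14 as CH2OH, 15-OH free)
Conditions: NaBH4, EtOH, 0 °C to rt
Reagents that add atoms: none
Why: Borohydride reduction of an alpha-hydroxy ester is activated by the neighbouring hydroxyl, whereas the unactivated secondary benzoate should survive.

Step 14
Reactants: 20 (1S,2S,3R,5R)-2-ethenyl-3-hydroxy-3-(hydroxymethyl)-5-methylcyclopentyl benzoate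
Product: 21 (1S,2S,3R,5R)-2-ethenyl-3-formyl-3-hydroxy-5-methylcyclopentyl benzoate (C14 aldehyde)
Conditions: Dess–Martin periodinane, CH2Cl2, 0 °C to rt
Reagents that add atoms: none
Why: Dess–Martin oxidation converts the primary alcohol to the aldehyde, the tertiary 15-OH cannot be oxidised, and the aldehyde has no alpha hydrogen.

Step 15
Reactants: 21 (1S,2S,3R,5R)-2-ethenyl-3-formyl-3-hydroxy-5-methylcyclopentyl benzoate; 9 (4R,5E)-4-[dimethyl(phenyl)silyl]-3,3-dimethylhept-5-en-2-one
Product: 22 14,15-diol: the core of 21 carrying on C15 the chain CH(OH)–CH(CH3)–CH=CH–C(CH3)2–COCH3 (13S,14R,11E)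
Conditions: TiCl4 (2.2 equiv), 2,6-di-tert-butyl-4-methylpyridine (1.1 equiv), CH2Cl2, −78 °C; then 9 (1.4 equiv); aq. NaHCO3
Reagents that add atoms: none
Why: In this Hosomi–Sakurai-type addition of a chiral (E)-crotylsilane, titanium ties O15 and the formyl oxygen into a five-membered chelate that is attacked from the C1H2 side (14R), while the silane reacts anti to silicon through an open transition state that gives the 13,14-syn pair (13S) and the E-C11=C12 bond.

Step 16
Reactants: 22 14,15-diol
Product: 23 14,15-diacetate of 22 (3-OBz, 4-vinyl, 9-ketone)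
Conditions: Ac2O, Et3N, DMAP, CH2Cl2, 40 °C
Reagents that add atoms: acetic anhydride CC(=O)OC(C)=O
Why: DMAP-catalysed acetylation under forcing conditions esterifies both the secondary 14-OH and the tertiary 15-OH with retention.

Step 17
Reactants: 23 14,15-diacetate; 24 methacrolein
Product: 25 target, (2R,3S,4S,13S,14R,15R)-14,15-diacetoxy-3-benzoyloxy-9-oxo-7,8-secojatropha-5E,11E-dien-7-al
Conditions: second-generation Hoveyda–Grubbs catalyst (10 mol %), 24 (10 equiv), CH2Cl2, 40 °C
Reagents that add atoms: none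
Why: Olefin cross-metathesis of the only terminal alkene with a 1,1-disubstituted electron-poor partner gives the E-trisubstituted enal, and the C11=C12 alkene next to the quaternary C10 should stay a spectator.

Compound list
1 | (S)-but-3-yn-2-ol | C[C@H](O)C#C | starting material
2 | dimethyl(phenyl)silane | C[SiH](C)c1ccccc1 | starting material
3 | (2S,3E)-4-[dimethyl(phenyl)silyl]but-3-en-2-ol | C[C@H](O)/C=C/[Si](C)(C)c1ccccc1 | intermediate
4 | 2-methylpropanoyl chloride | CC(C)C(=O)Cl | starting material
5 | (2S,3E)-4-[dimethyl(phenyl)silyl]but-3-en-2-yl 2-methylpropanoate | C[C@H](OC(=O)C(C)C)/C=C/[Si](C)(C)c1ccccc1 | intermediate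
6 | trimethylsilyl ketene acetal of 5 | C[C@H](OC(O[Si](C)(C)C)=C(C)C)/C=C/[Si](C)(C)c1ccccc1 | intermediate
7 | trimethylsilyl (3R,4E)-3-[dimethyl(phenyl)silyl]-2,2-dimethylhex-4-enoate | C[Si](C)(C)OC(=O)C(C)(C)[C@@H](/C=C/C)[Si](C)(C)c1ccccc1 | intermediate
8 | (3R,4E)-3-[dimethyl(phenyl)silyl]-2,2-dimethylhex-4-enoic acid | OC(=O)C(C)(C)[C@@H](/C=C/C)[Si](C)(C)c1ccccc1 | intermediate
9 | (4R,5E)-4-[dimethyl(phenyl)silyl]-3,3-dimethylhept-5-en-2-one | CC(=O)C(C)(C)[C@@H](/C=C/C)[Si](C)(C)c1ccccc1 | intermediate
10 | (−)-shikimic acid | OC(=O)C1=C[C@@H](O)[C@@H](O)[C@H](O)C1 | starting material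
11 | methyl shikimate | COC(=O)C1=C[C@@H](O)[C@@H](O)[C@H](O)C1 | intermediate
12 | methyl (1S,5R,6R)-5-hydroxy-7-oxabicyclo[4.1.0]hept-3-ene-3-carboxylate | COC(=O)C1=C[C@@H](O)[C@H]2O[C@H]2C1 | intermediate
13 | methyl (3R,4S,5R)-3,4-dihydroxy-5-methylcyclohex-1-ene-1-carboxylate | COC(=O)C1=C[C@@H](O)[C@@H](O)[C@H](C)C1 | intermediate
14 | methyl (3R,4S,5R)-4-(benzoyloxy)-3-hydroxy-5-methylcyclohex-1-ene-1-carboxylate | COC(=O)C1=C[C@@H](O)[C@@H](OC(=O)c2ccccc2)[C@H](C)C1 | intermediate
15 | cyclic osmate ester of 16 at O15/O4 (TMEDA ligand not drawn) | COC(=O)[C@@]1(O[Os]2(=O)=O)C[C@@H](C)[C@H](OC(=O)c3ccccc3)[C@H](O)[C@@H]1O2 | intermediate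
16 | methyl (1R,2S,3R,4S,5R)-4-(benzoyloxy)-1,2,3-trihydroxy-5-methylcyclohexane-1-carboxylate | COC(=O)[C@@]1(O)C[C@@H](C)[C@H](OC(=O)c2ccccc2)[C@H](O)[C@@H]1O | intermediate
17 | methyl (1R,2S,3S,4S,5R)-4-(benzoyloxy)-1,3-dihydroxy-5-methyl-2-(tosyloxy)cyclohexane-1-carboxylate | COC(=O)[C@@]1(O)C[C@@H](C)[C@H](OC(=O)c2ccccc2)[C@H](O)[C@@H]1OS(=O)(=O)c3ccc(C)cc3 | intermediate
18 | methyl (1R,2S,3S,4R)-3-(benzoyloxy)-2-formyl-1-hydroxy-4-methylcyclopentane-1-carboxylate | COC(=O)[C@@]1(O)C[C@@H](C)[C@H](OC(=O)c2ccccc2)[C@@H]1C=O | intermediate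
19 | methyl (1R,2S,3S,4R)-3-(benzoyloxy)-2-ethenyl-1-hydroxy-4-methylcyclopentane-1-carboxylate | COC(=O)[C@@]1(O)C[C@@H](C)[C@H](OC(=O)c2ccccc2)[C@@H]1C=C | intermediate
20 | (1S,2S,3R,5R)-2-ethenyl-3-hydroxy-3-(hydroxymethyl)-5-methylcyclopentyl benzoate | OC[C@@]1(O)C[C@@H](C)[C@H](OC(=O)c2ccccc2)[C@@H]1C=C | intermediate
21 | (1S,2S,3R,5R)-2-ethenyl-3-formyl-3-hydroxy-5-methylcyclopentyl benzoate | O=C[C@@]1(O)C[C@@H](C)[C@H](OC(=O)c2ccccc2)[C@@H]1C=C | intermediate
22 | 14,15-diol (2R,3S,4S,13S,14R,15R,11E) with 3-OBz, 4-vinyl and 9-ketone | O[C@H]([C@@H](C)/C=C/C(C)(C)C(C)=O)[C@@]1(O)C[C@@H](C)[C@H](OC(=O)c2ccccc2)[C@@H]1C=C | intermediate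
23 | 14,15-diacetate of 22 | CC(=O)O[C@H]([C@@H](C)/C=C/C(C)(C)C(C)=O)[C@@]1(OC(C)=O)C[C@@H](C)[C@H](OC(=O)c2ccccc2)[C@@H]1C=C | intermediate
24 | methacrolein | CC(=C)C=O | starting material
25 | CNP0489076.1 | CC(=O)O[C@H]([C@@H](C)/C=C/C(C)(C)C(C)=O)[C@@]1(OC(C)=O)C[C@@H](C)[C@H](OC(=O)c2ccccc2)[C@@H]1/C=C(\C)C=O | target

Total step count: 17. Longest linear sequence: 13 steps (steps 5 to 17, from shikimic acid). Steps 1 to 4 form the convergent branch.

Steps most likely to fail

Step 11. Three processes could defeat the shift.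
- Heterolysis of a sulfonate flanked by three oxygenated carbons may be slow.
- The tertiary O15 may push and send C1 instead of C3 to C4.
- The aldol-type product may be lost by retro-aldol cleavage or by elimination of benzoate while it sits on aluminium.

The fallback sets out from triol 16, leaves out tosylate 17, and comes back at aldehyde 18. The triol is treated with PPh3 and DIAD in toluene without an external acid. The cis-diol O4/O5 is taken up as an oxyphosphonium or dioxaphosphorane species, which ionises at the equatorial C4–O bond in a neutral medium. The same antiperiplanar C5–C3 bond migrates while the betaine removes the O5 proton. This dehydrative Mitsunobu-type activation makes no new compound (F0).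

Step 9. The electron-poor trisubstituted enoate may react sluggishly. The hydrogen bond from O5–H may also fail to override the intrinsic preference for attack anti to the allylic oxygen, which would give poor facial selectivity at C15/C4.

The fallback sets out from 14 and comes back at 18. It replaces direction by steric control after epimerising C5.
- MnO2 oxidises the allylic alcohol to methyl (4S,5R)-4-(benzoyloxy)-5-methyl-3-oxocyclohex-1-ene-1-carboxylate F1.
- Luche reduction (NaBH4, CeCl3·7H2O, MeOH) by axial hydride attack gives the pseudoequatorial 3-epimer, methyl (3S,4S,5R)-4-(benzoyloxy)-3-hydroxy-5-methylcyclohex-1-ene-1-carboxylate F2.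
- TBSOTf and 2,6-lutidine give its tert-butyldimethylsilyl ether F3.
- Catalytic OsO4 with NMO attacks anti to the silyloxy group, which is now the required face, and gives the 1,2-diol F4.
- TsCl, Et3N and catalytic Bu2SnO sulfonylate the only secondary hydroxyl to give tosylate F5.
- HF·pyridine frees O5 to give the hydroxy tosylate F6, the C5 epimer of 17.
- Et2AlCl, as in step 11, triggers the same shift. C5 loses its stereocenter in the shift, so 18 results.

Step 17. The vinyl group sits on a carbon between two acyloxy-bearing ring carbons, so initiation on it may be slow. Catalyst decay and methacrolein self-reaction may then win.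

The fallback sets out from 23 and comes back at 25. Lemieux–Johnson cleavage (OsO4 cat., NaIO4, 2,6-lutidine, dioxane/H2O) takes the monosubstituted alkene in preference to the hindered C11=C12 bond. It gives the C5 aldehyde F7, the 4-formyl analogue of 23. A Wittig reaction with 2-(triphenylphosphoranylidene)propanal in toluene then builds the E-enal.

Further compounds
F0 | step 11 | none | none
F1 | step 9 | methyl (4S,5R)-4-(benzoyloxy)-5-methyl-3-oxocyclohex-1-ene-1-carboxylate | COC(=O)C1=CC(=O)[C@@H](OC(=O)c2ccccc2)[C@H](C)C1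
F2 | step 9 | methyl (3S,4S,5R)-4-(benzoyloxy)-3-hydroxy-5-methylcyclohex-1-ene-1-carboxylate | COC(=O)C1=C[C@H](O)[C@@H](OC(=O)c2ccccc2)[C@H](C)C1
F3 | step 9 | methyl (3S,4S,5R)-4-(benzoyloxy)-3-[(tert-butyldimethylsilyl)oxy]-5-methylcyclohex-1-ene-1-carboxylate | COC(=O)C1=C[C@H](O[Si](C)(C)C(C)(C)C)[C@@H](OC(=O)c2ccccc2)[C@H](C)C1
F4 | step 9 | methyl (1R,2S,3S,4S,5R)-4-(benzoyloxy)-3-[(tert-butyldimethylsilyl)oxy]-1,2-dihydroxy-5-methylcyclohexane-1-carboxylate | COC(=O)[C@@]1(O)C[C@@H](C)[C@H](OC(=O)c2ccccc2)[C@@H](O[Si](C)(C)C(C)(C)C)[C@@H]1O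
F5 | step 9 | methyl (1R,2S,3R,4S,5R)-4-(benzoyloxy)-3-[(tert-butyldimethylsilyl)oxy]-1-hydroxy-5-methyl-2-(tosyloxy)cyclohexane-1-carboxylate | COC(=O)[C@@]1(O)C[C@@H](C)[C@H](OC(=O)c2ccccc2)[C@@H](O[Si](C)(C)C(C)(C)C)[C@@H]1OS(=O)(=O)c3ccc(C)cc3
F6 | step 9 | methyl (1R,2S,3R,4S,5R)-4-(benzoyloxy)-1,3-dihydroxy-5-methyl-2-(tosyloxy)cyclohexane-1-carboxylate | COC(=O)[C@@]1(O)C[C@@H](C)[C@H](OC(=O)c2ccccc2)[C@@H](O)[C@@H]1OS(=O)(=O)c3ccc(C)cc3
F7 | step 17 | 4-formyl analogue of 23 (C5 aldehyde, 14,15-diacetate, 3-benzoate) | CC(=O)O[C@H]([C@@H](C)/C=C/C(C)(C)C(C)=O)[C@@]1(OC(C)=O)C[C@@H](C)[C@H](OC(=O)c2ccccc2)[C@@H]1C=O
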